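Two mirror-image substrates in one flask meet the same free catalyst and the same coupling partner at each moment, so on the two suspected coupling steps, and as long as the substrates do not turn into each other, the logarithm of the fraction left of one stays a fixed multiple of that of the other, however catalyst and partner fade.

all flasks: left-handed substrate 0.10 M; right-handed substrate 0.10 M

| flask | coupling partner | free catalyst | remark | time |
|---|---|---|---|---|
| violet | 0.40 M (fed, over 30 s) | 6.4 mM | run made earlier |  |
| green | 0.40 M (fed, over 30 s) | 10 mM | run made earlier |  |
| grey | 0.40 M (fed, over 30 s) | 16 mM | run made earlier |  |
| eta | 0.400 M (fed, over 30 s) | 5.0 mM |  | 5.0 min |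
| gamma | 0.400 M (fed, over 30 s) | 20 mM |  | 5.0 min |

| run | time / min | right-handed substrate / % | left-handed substrate / % |
|---|---|---|---|
| violet | 0.250 | 48 | 50 |
| violet | 0.667 | 44 | 39 |
| violet | 1.50 | 38 | 27 |
| violet | 4.00 | 33 | 20 |
| green | 0.417 | 49 | 38 |
| green | 1.33 | 34 | 18 |
| green | 2.50 | 27 | 10 |
| green | 4.00 | 27 | 7 |
| grey | 0.417 | 44 | 34 |
| grey | 1.33 | 32 | 11 |
| grey | 2.50 | 23 | 6 |
| grey | 4.00 | 21 | 3 |

(each reading ± 1.5 percentage points)
1. the winner by excess of right-handed substrate over left-handed substrate among what is left of the two; "neither" if no more than 2 percentage points parts them (eta / gamma / neither)
2. excess of right-handed substrate over left-handed substrate among what is left of the two at the end, eta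
3. excess of right-handed substrate over left-handed substrate among what is left of the two at the end, gamma
- free catalyst is single-handed; left-handed substrate and right-handed substrate are mirror images of each other, charged as a racemate, each of them at the stated concentration
- the numbers in the tables scatter with a standard deviation of 1.5 percentage points
- on the list of suspects stand: left-handed product <-> right-handed product; coupling partner + free catalyst -> spent catalyst; coupling partner -> decomposed reagent; coupling partner + free catalyst + left-handed substrate -> free catalyst + left-handed product; coupling partner + free catalyst + right-handed substrate -> free catalyst + right-handed product; left-handed substrate <-> right-handed substrate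
- an excess is the difference of the two amounts in percent of their sum
- an excess is below zero if the other one leads

Take decadic logarithms, each fraction counted on its own charge, and let s be the logarithm for the left-handed substrate divided by that for the right-handed substrate. The green run at 2.50 min, with 10% left-handed and 27% right-handed, gives s = 2.61, and this ratio, the selectivity factor, is what the reckoning carries. Violet at 4.00 min reads 2.21 and grey 3.24, but grey's left-handed reading of 3% carries a scatter of 1.5 percentage points. If y is minus the logarithm for the right-handed substrate, right-handed stands over left-handed by a factor of ten to the power (s − 1)y, which gives the excess.

In this reckoning each setting then acts through y. The catalyst moves y from 0.180 in violet to 0.377 in grey at 4.00 min, which on logarithms is a power n = 0.803 of the catalyst charge. The green right-handed readings stand at 27% at 2.50 min and 27% at 4.00 min, so this reckoning lets the readings at 4.00 min stand for the asked time. Partner charge and feed time are equal in the three runs, so these give no reading of them; by hand, less partner lowers y and leaves s as it is. Scaling y by the power n gives 0.148 for eta and 0.451 for gamma, hence excesses of 26.8% and 68.4%.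

The forecast names gamma, with 21% for eta and 79% for gamma, on the ground that “The final excess is therefore set by how much catalyst is charged.” It agrees with this reckoning on the winner and differs from it on both excesses.

The flasks give gamma, with 26.5% for eta and 69.1% for gamma, from these equations:

    left-handed product ⇌ right-handed product (k = 0.00110 /s)
    coupling partner + free catalyst → spent catalyst (k = 0.0190 /M/s)
    coupling partner → decomposed reagent (k = 0.00550 /s)
    coupling partner + free catalyst + left-handed substrate → free catalyst + left-handed product (k = 6.40 /M²/s)
    coupling partner + free catalyst + right-handed substrate → free catalyst + right-handed product (k = 2.30 /M²/s)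
    left-handed substrate ⇌ right-handed substrate (k = 3.40 × 10⁻⁴ /s)

The forecast stands below the flask for eta and above it for gamma. With s, gamma's remaining 5.3% of its left-handed charge gives an excess of 71.9%, against 69.1% in the flask. A neighbouring flask repeats gamma with 0.10 M of coupling partner instead of 0.400 M, and at 5.00 min it keeps 54% of its left-handed charge, for which the same reckoning gives 18.5%. That flask stands at 17.4%.

The numbers in the tables were generated by integration for substances that don't exist; noise was put on by code.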